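| setting | north | north-east | south-east | flask |
|---|---|---|---|---|
| J | 20 mM | 20 mM | 20 mM | 20 mM |
| X | 1.1 µM | 1.1 µM | 1.1 µM | 1.1 µM |
| L | 0.14 µM | 0.14 µM | 0.28 µM | 0.14 µM |
| G | 7.3 µM | 11 µM | 5.2 µM | 5.2 µM |
| remark | run made earlier | run made earlier | run made earlier |  |

- north (time / min: D / %, J / %): 0.250: 4, 98; 0.417: 4, 96; 0.667: 3, 92; 1.00: 10, 91; 2.00: 20, 80; 3.00: 28, 71
- north-east (time / min: D / %, J / %): 0.250: 1, 99; 0.417: 2, 98; 0.667: 4, 95; 1.00: 7, 92; 2.00: 13, 85; 3.00: 23, 82
- south-east (time / min: D / %, J / %): 0.250: 6, 99; 0.833: 11, 88; 1.33: 15, 85; 2.00: 21, 78; 3.00: 31, 68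

(scatter of a reading: 1.5 percentage points)

- reactions considered so far: J + X -> D + X; X + G <-> Z; X + L -> Q
- no earlier run changes the charge of X; that part of a forecast is a guess

* apparent order in X when 10% of the J are converted (percent change of the rate of making D for one percent more X charged)

**Late rates.** Late in the earlier runs, at 3.00 min, take the mean of D gained and J lost: north reads 28.5%, north-east 20.5%, south-east 31.5%.

**Working share.** Suppose each L removes one X for good, as the limiting reagent of that step. Then one minus L charged over X charged, 87.3% in your flask, is the working share, the part of the X charge that L leaves. One percent more X then gives 1.15 percent more working X, and that is the order if G holds a fixed share of it.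

**G's hold.** North and north-east have the same working share, and the ratio of these two readings is 1.39. As a reading, that puts the G level holding half of the working X at 1.98 X charges. This level predicts south-east over north as 1.10, and the readings give 1.11. By this reading, 29.6% of working X stays free in your flask.

**Weak link.** The fixed share is the weak link: by this reckoning, Z takes 13.0% of the flask's G. Divide 1.15 by one minus Z's share of working X times that amount of G, and my order is 1.26.

**Forecast.** Working from "I treat L as a fast, tight, stoichiometric kill of X", the forecast gives 1.22, lower than my figure.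

**The flask.** The flask gives 1.3, and the forecast stands within the margin asked.

    J + X → D + X, rate k1*[J]*[X]/(1 + ([J]/Km1) + ([D]/Kp1)) (36.3 mM, 37.2 mM, k = 17400 /M/s)
    X + G ⇌ Z, settled at all times (K = 8.09 × 10⁵ /M)
    X + L → Q (k = 2.26 × 10⁵ /M/s)

**L's clock.** With X at 19.4% of the catalyst, L in the flask halves every 0.240 min, shorter than the 0.702 min taken to reach 10% conversion. At 3.00 min, X and Z together hold 87.3% of the catalyst, the working share of 87.3%, beside 12.7% in Q, with L at 0.0176% of its charge.

All runs are calculated on assumed constants; the scatter is artificial.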